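## Structural features

The target is a flavanone. Benzo ring A is fused along C4a–C8a to the dihydropyranone ring C (O1, C2, C3, C4, C4a, C8a), and C2 carries the aryl ring B. Ring A has one free hydroxyl at C7, para to C4a and meta to C8a. Ring B carries a 4'-methoxy group flanked by two 3-methylbut-2-enyl (prenyl) chains at C3' and C5', so it is symmetric about its C1'–C4' axis. The only stereocentre is C2 (S), with no stereocentre next to it. It is benzylic, bears the ring oxygen and lies β to the C4 ketone, so base can open ring C by retro-oxa-Michael reaction to the achiral 2'-hydroxychalcone and racemise it. The fragile groups are the two trisubstituted prenyl olefins (acid, electrophilic halogen, hydrogenation, oxidants), the free phenol and the C2 centre, while the aryl methyl ether must survive every deprotection. The real difficulty is twofold: to build ring C with the ring A oxygen in the right orientation (C7–O para to the acyl-bearing carbon), and to set C2 late, enantioselectively and without base, in the presence of the prenyl groups. The key step uses the fact that O1 on C8a and the carbonyl carbon C4 on C4a sit on adjacent carbons of ring A. An aryne C4a≡C8a installs exactly this ortho oxygen/acyl pair when it inserts into a carboxyl C–O bond, and the phenoxide so formed is placed to close ring C onto the alkyne that becomes C2=C3.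

## Logic of the disconnections

**20 ⇒ 19.** The O7–CH2 bond of an acetal protecting group is cut. The phenol has to be masked through the fluoride, palladium and copper hydride steps; a silyl ether would not survive fluoride and a benzyl ether could not be removed without reducing the prenyl olefins. The forward step must use acid mild enough to leave the olefins, the methyl ether and C2 alone.

**19 ⇒ 17 (through 18).** The C2–H bond, and with it the stereocentre, is removed, which leads back to a flat, achiral flavone. This takes all stereochemistry out of the earlier steps. The forward step must distinguish the two faces of a weakly electrophilic vinylogous ester and must not reduce isolated olefins. A nucleophilic copper hydride under a chiral bisphosphine meets both demands, and trapping as 18 stops the reduction at the ketone oxidation level.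

**17 ⇒ 16.** The C5–H bond is exchanged for C5–Br. The bromine has no place in the target; it is put back only because it controls the orientation of the ring-forming step. The forward step must remove an aryl bromide without touching the C2=C3 bond or the prenyl groups.

**16 ⇒ 6 + 13 (through 14 and 15).** Three bonds of ring C are cut: O1–C8a and C4–C4a (aryne insertion into the carboxyl C–O bond) and O1–C2 (phenoxide addition to the ynone). This splits the molecule into two fragments of similar size and makes ring C and the ring A pattern in one operation. The forward step needs one orientation of addition to an unsymmetrical aryne, acyl transfer faster than protonation of the aryl anion, and 6-endo in preference to 5-exo closure.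

**6 ⇒ 3 (through 4 and 5).** The aryl C–Si bond and the O–S bond are cut. A retro-Brook rearrangement turns one of two equivalent C–Br bonds into the C–Si bond and leaves the other bromine beside the triflate, so the aryne precursor and its control element come from one symmetric dibromophenol. The forward step needs exactly one bromine–lithium exchange.

**3 ⇒ 2 ⇒ 1.** Two C–Br bonds ortho to the free hydroxyl and then one O–CH2 bond are cut, back to a symmetric diphenol. The forward bromination must be non-acidic (acetal) and ortho to the hydroxyl only, and the mono-protection relies on an excess of 1.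

**13 ⇒ 11 (through 12) ⇒ 10.** The C–CO2H bond is cut to an acetylide, the alkyne is traced to a dibromo-olefin and this to an aldehyde. The three-carbon acid chain thus comes from a formyl group by one-carbon homologation and carboxylation. The forward steps must avoid electrophilic bromine and strong acid near the prenyl groups.

**10 ⇒ 8 + 9.** Both aryl–CH2 bonds are cut at once, a twofold cross-coupling on a symmetric dibromide. The forward step must transfer the allyl unit through its boron-bearing carbon (linear prenyl, not 1,1-dimethylallyl).

**8 ⇒ 7.** The O–CH3 bond is cut; a simple O-alkylation of a hindered but acidic phenol.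

## Other disconnections considered

**Alternative 1:** The cut is the C3=C4 bond of ring C, taken at the enol-ether oxidation level.
- **Forward key step:** the diene A2, an (S)-configured aryl 1-arylallyl ether with a 1-(tert-butyldimethylsilyloxy)vinyl group on C4a, would be closed with the second-generation Grubbs catalyst to the cyclic silyl enol ether A1, with loss of ethylene. Mild hydrolysis of A1 would give 19, and step 11 would finish.
- **In favour:** C2 would be set in an open-chain precursor by a branch-selective asymmetric allylic etherification ([Ir(cod)Cl]2 with a chiral phosphoramidite). Ring C would arrive directly at the flavanone oxidation level, so no control halogen and no enantioselective reduction of a flavone would be needed.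
- **Against, here:** A2 holds four olefins. The ruthenium methylidene and the ethylene set free could degrade the two prenyl olefins during a slow closure onto a hindered, electron-rich 1,1-disubstituted enol ether. The benzylic, allylic aryl ether of A2 could rearrange in a [3,3] sense or ionise at the temperature such a closure needs. The chelated ortho-acylphenol needed for the etherification is a weak nucleophile.
- **Comparison:** in stereochemical logic alternative 1 is the better plan, because no reagent has to tell apart the faces of a flat vinylogous ester. In step count the two are about equal, since both would use 10. In chemoselectivity the chosen plan is better: fluoride and a carboxylate-trapped aryne should ignore prenyl groups, whereas a metathesis catalyst cannot be relied on to do so.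

**Alternative 2:** Three bonds are cut at once, C4a–C4 and C4–C3 at the carbonyl carbon and O1–C2. This leads back to the iodophenol A4, carbon monoxide and the arylacetylene A5.
- **Forward key step:** PdCl2(PPh3)2 in diethylamine would insert CO into the aryl–palladium bond derived from A4 and couple the acyl palladium species with A5 to an ortho-hydroxyaryl ynone. The amine would steer the 6-endo closure to the flavone A3. A3 is the same compound as 17, so this plan would join the chosen route two steps before the end.
- **In favour:** the iodine of A4 fixes the ring A orientation with no auxiliary substituent, so no bromine has to be removed. A5 would be one step from 11 (aqueous quench of the acetylide), and the silyl triflate synthesis is replaced by a shorter phenol synthesis.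
- **Against, here:** a toxic gas is needed. Direct CO-free coupling to a 2-arylbenzofuran and 5-exo closure to an aurone are competing channels. A4 must be made regioselectively (free hydroxyl ortho to iodine, MOM ether para to iodine) from a resorcinol-type diol, which is not trivial.
- **Comparison:** the last bond-forming event is mechanistically the same in both plans (an ortho-oxido ynone closing 6-endo), and both are convergent with the same ring B fragment. Alternative 2 is the better in step economy (no silylation–rearrangement–triflation and no hydrodebromination) and at least the equal in regiochemical certainty. The chosen plan is better only in that ring formation needs no transition metal and no CO.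

**Alternative 3:** The cut is the aryl ether bond O1–C8a.
- **Forward key step:** the bromo diol A7, whose two carbinol centres would come from an aldol reaction followed by ketone reduction, would be cyclised with CuI, a phenanthroline ligand and Cs2CO3. Only the C2 alkoxide can reach C8a through a six-membered transition state. Because the C2–O bond is not broken, the configuration at C2 would be retained in the chromanol A6. Oxidation of the C4 carbinol of A6 would give 19.
- **In favour:** C2 is set early on an sp3 carbon, and no later step forms or breaks a bond at C2. Intramolecular copper-catalysed etherification tolerates prenyl and MOM groups. The ring A orientation is fixed by the bromine position without a removable auxiliary.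
- **Against, here:** the carbonyl must be carried as an alcohol through the basic coupling, because a β-hydroxy ketone would eliminate or undergo retro-aldol cleavage. One reduction and one re-oxidation are therefore spent on C4, whose configuration is destroyed at the end. An enantioselective aldol of a methyl ketone with an aromatic aldehyde is not among the reliable aldol classes. Hot Cs2CO3 with a secondary benzylic alkoxide invites dehydration and reductive loss of bromine.
- **Comparison:** alternative 3 is the equal or the better of the chosen plan in the security of the stereocentre once it exists. The chosen plan is better in convergence and length (one ring-forming step from two fragments against aldol, reduction, coupling and oxidation) and has no redox detour at C4. It pays for this with the late asymmetric reduction.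

Key step: step 8

**Remarks before the steps**
- The mapping of the key step was checked atom by atom and needs no correction. The aryne carbon next to bromine becomes C4a, the distal aryne carbon becomes C8a, and the OMOM group para to the former lands at C7.
- Bromine is kept as the control element: it is the smallest group that polarises the aryne strongly and can still be removed under conditions that spare the olefins.
- Assumption: the ligand antipode in step 10 is written as (S). Which antipode delivers hydride to the face giving (2S) on a 2-arylchromen-4-one must be confirmed on a trial run, and the antipodal ligand is used if the sense is opposite.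
- IPent stands for 1,3-bis[2,6-di(pentan-3-yl)phenyl]imidazol-2-ylidene.

## Route

Step 1
Reactants: 1 hydroquinone (benzene-1,4-diol)
Product: 2 4-(methoxymethoxy)phenol
Conditions: 1 (3 equiv), NaH (1 equiv), DMF, 0 °C; MOMCl (1 equiv), 0 °C → rt, under argon
Reagents that add atoms: chloromethyl methyl ether, COCCl
Why: Williamson-type O-alkylation of the mono-phenoxide by the α-chloro ether; the excess of 1 keeps bis-ether formation low and unreacted 1 is removed by aqueous washing.

Step 2
Reactants: 2 4-(methoxymethoxy)phenol
Product: 3 2,6-dibromo-4-(methoxymethoxy)phenol
Conditions: NBS (2.05 equiv), i-Pr2NH (10 mol%), CH2Cl2, 0 °C → rt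
Reagents that add atoms: N-bromosuccinimide, O=C1CCC(=O)N1Br
Why: Electrophilic aromatic bromination; the amine-catalysed NBS protocol brominates ortho to the free hydroxyl (para is blocked) under non-acidic conditions, so the MOM acetal should survive.

Step 3
Reactants: 3 2,6-dibromo-4-(methoxymethoxy)phenol
Product: 6 2-bromo-4-(methoxymethoxy)-6-(trimethylsilyl)phenyl trifluoromethanesulfonate, via aryl trimethylsilyl ether 4 (not isolated), via lithium silylphenoxide 5 (not isolated)
Conditions: HMDS, THF, 70 °C, evaporate; n-BuLi (1.05 equiv), THF, −100 → −78 °C; Tf2O, −78 → 0 °C
Reagents that add atoms: hexamethyldisilazane, C[Si](C)(C)N[Si](C)(C)C; trifluoromethanesulfonic anhydride, O=S(=O)(OS(=O)(=O)C(F)(F)F)C(F)(F)F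
Why: O-Silylation gives 4; bromine–lithium exchange at one of its two equivalent C–Br bonds triggers a 1,3 O→C silyl shift (retro-Brook rearrangement) to phenoxide 5, which Tf2O sulfonylates on oxygen. This is the established way to ortho-silylaryl triflates that keep a halogen beside the triflate.

Step 4
Reactants: 7 3,5-dibromo-4-hydroxybenzaldehyde
Product: 8 3,5-dibromo-4-methoxybenzaldehyde
Conditions: MeI, K2CO3, DMF, rt
Reagents that add atoms: iodomethane, CI
Why: Williamson O-methylation of the acidic, bromine-flanked phenol; the phenoxide is hindered but iodomethane is small.

Step 5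
Reactants: 8 3,5-dibromo-4-methoxybenzaldehyde; 9 prenylboronic acid pinacol ester (4,4,5,5-tetramethyl-2-(3-methylbut-2-enyl)-1,3,2-dioxaborolane)
Product: 10 4-methoxy-3,5-bis(3-methylbut-2-enyl)benzaldehyde
Conditions: 9 (2.6 equiv), PdCl2(IPent)(3-chloropyridine) (4 mol%), 5 M aq KOH, THF, 70 °C
Reagents that add atoms: none
Why: Twofold Suzuki–Miyaura coupling of an allylboronate; with the bulky N-heterocyclic carbene ligand the allyl unit is transferred through its boron-bearing carbon, which should give the linear prenyl arene and not the 1,1-dimethylallyl isomer. The non-enolisable aldehyde stays in the organic phase of the biphasic mixture.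

Step 6
Reactants: 10 4-methoxy-3,5-bis(3-methylbut-2-enyl)benzaldehyde
Product: 11 5-(2,2-dibromoethenyl)-2-methoxy-1,3-bis(3-methylbut-2-enyl)benzene
Conditions: CBr4, PPh3, Zn dust, CH2Cl2, rt (reagent preformed), then 10, 0 °C → rt
Reagents that add atoms: carbon tetrabromide, BrC(Br)(Br)Br
Why: Ramirez dibromo-olefination (first half of the Corey–Fuchs sequence) through the ylide Ph3P=CBr2; zinc takes up the bromine so that neither Ph3PBr2 nor HBr is present to attack the prenyl olefins.

Step 7
Reactants: 11 5-(2,2-dibromoethenyl)-2-methoxy-1,3-bis(3-methylbut-2-enyl)benzene
Product: 13 3-[4-methoxy-3,5-bis(3-methylbut-2-enyl)phenyl]prop-2-ynoic acid, via lithium arylacetylide 12 (not isolated)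
Conditions: n-BuLi (2.2 equiv), THF, −78 °C; CO2 (dry gas), −78 → 0 °C; cold 1 M HCl work-up
Reagents that add atoms: carbon dioxide, O=C=O
Why: Second half of the Corey–Fuchs sequence: bromine–lithium exchange and a Fritsch–Buttenberg–Wiechell-type 1,2-shift give the alkyne, which the second equivalent of n-BuLi lithiates to 12. Carboxylation of the acetylide and acidification should give the propiolic acid.

Step 8
Reactants: 6 2-bromo-4-(methoxymethoxy)-6-(trimethylsilyl)phenyl trifluoromethanesulfonate; 13 3-[4-methoxy-3,5-bis(3-methylbut-2-enyl)phenyl]prop-2-ynoic acid
Product: 16 5-bromo-7-(methoxymethoxy)-2-[4-methoxy-3,5-bis(3-methylbut-2-enyl)phenyl]chromen-4-one, via 3-bromo-5-(methoxymethoxy)benzyne 14 (not isolated), via caesium ortho-acylphenoxide 15 (not isolated)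
Conditions: 6 (1.5 equiv), 13 (1 equiv), CsF (4 equiv), THF, 125 °C, sealed tube
Reagents that add atoms: none
Why: Fluoride attacks silicon of 6 and triflate leaves, giving aryne 14; the caesium carboxylate of 13 adds through oxygen to the aryne carbon remote from bromine (future C8a), because the C–Br bond distorts the aryne so that this carbon is the more linear, more electrophilic one and the developing carbanion at the other carbon (future C4a) lies beside the electron-withdrawing C–Br bond. The aryl anion then attacks its own ester carbonyl to a four-membered benzoxetene alkoxide that opens to the ortho-acylphenoxide 15, a net insertion of the aryne into the carboxyl C–O bond (bonds O1–C8a and C4–C4a). The closest known reaction type is the fluoride-induced C–O insertion of arynes into carboxylic acids, which with alkynoic acids runs on to chromones and flavones; fixing the orientation with a halogen beside the aryne follows the known behaviour of 3-haloarynes toward other nucleophiles. Phenoxide 15 adds to the β-carbon of the ynone in a 6-endo-dig oxa-Michael closure (bond O1–C2) that forms ring C, and protonation at C3 gives the pyranone. No stereocentre is formed. Three selectivities are needed: orientation on the aryne (secured by the bromine at C5, which should outweigh the weak effect of the remote OMOM group), acyl transfer ahead of protonation of the aryl anion (helped by aprotic THF, high temperature and excess CsF that keeps the acid as its carboxylate), and 6-endo over 5-exo closure (secured by the polarisation of the ynone and the stability of the 4-pyranone). The prenyl olefins, the aryl ethers and the MOM acetal should be much slower partners for the aryne than the carboxylate and are inert to fluoride.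

Step 9
Reactants: 16 5-bromo-7-(methoxymethoxy)-2-[4-methoxy-3,5-bis(3-methylbut-2-enyl)phenyl]chromen-4-one
Product: 17 7-(methoxymethoxy)-2-[4-methoxy-3,5-bis(3-methylbut-2-enyl)phenyl]chromen-4-one
Conditions: Pd(OAc)2 (5 mol%), PPh3 (20 mol%), HCO2Na (3 equiv), DMF, 90 °C
Reagents that add atoms: none
Why: Palladium-catalysed hydrodehalogenation: oxidative addition of zerovalent palladium into the C5–Br bond, bromide–formate exchange, loss of CO2 and C–H reductive elimination. Isolated trisubstituted olefins and the pyranone double bond are not substrates for this cycle.

Step 10
Reactants: 17 7-(methoxymethoxy)-2-[4-methoxy-3,5-bis(3-methylbut-2-enyl)phenyl]chromen-4-one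
Product: 19 (2S)-7-(methoxymethoxy)-2-[4-methoxy-3,5-bis(3-methylbut-2-enyl)phenyl]chroman-4-one, via diethoxy(methyl)silyl enol ether 18 (not isolated)
Conditions: Cu(OAc)2 (5 mol%), (S)-DTBM-SEGPHOS (5.5 mol%), (EtO)2MeSiH (3 equiv), toluene, 0 °C → rt; then AcOH/H2O/THF, 0 °C
Reagents that add atoms: none
Why: Asymmetric copper hydride conjugate reduction, a reaction known for β,β-disubstituted cyclic enones and chromen-4-ones: the ligated copper hydride formed from Cu(OAc)2 and the silane adds hydride to C2, and the chiral pocket of the bisphosphine selects the face that gives (2S). The copper enolate is silylated to 18, which prevents over-reduction and keeps the medium non-basic; mild aqueous acid then releases the ketone without touching C2 or the prenyl olefins.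

Step 11
Reactants: 19 (2S)-7-(methoxymethoxy)-2-[4-methoxy-3,5-bis(3-methylbut-2-enyl)phenyl]chroman-4-one
Product: 20 (2S)-7-hydroxy-2-[4-methoxy-3,5-bis(3-methylbut-2-enyl)phenyl]chroman-4-one (target)
Conditions: HCl (1.25 M in MeOH), MeOH/THF, 0 °C → rt
Reagents that add atoms: none
Why: Acid-catalysed acetal exchange of the MOM ether with methanol; the conditions should be too mild to hydrate the prenyl olefins or cleave the aryl methyl ether. Acid, unlike base, does not open ring C, so the C2 configuration should be kept.

## Compound list

1 | hydroquinone (benzene-1,4-diol) | Oc1ccc(O)cc1 | starting material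
2 | 4-(methoxymethoxy)phenol | COCOc1ccc(O)cc1 | intermediate
3 | 2,6-dibromo-4-(methoxymethoxy)phenol | COCOc1cc(Br)c(O)c(Br)c1 | intermediate
4 | [2,6-dibromo-4-(methoxymethoxy)phenoxy]trimethylsilane | COCOc1cc(Br)c(O[Si](C)(C)C)c(Br)c1 | intermediate (not isolated)
5 | lithium 2-bromo-4-(methoxymethoxy)-6-(trimethylsilyl)phenoxide | [Li+].[O-]c1c(Br)cc(OCOC)cc1[Si](C)(C)C | intermediate (not isolated)
6 | 2-bromo-4-(methoxymethoxy)-6-(trimethylsilyl)phenyl trifluoromethanesulfonate | C[Si](C)(C)c1cc(OCOC)cc(Br)c1OS(=O)(=O)C(F)(F)F | intermediate
7 | 3,5-dibromo-4-hydroxybenzaldehyde | O=Cc1cc(Br)c(O)c(Br)c1 | starting material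
8 | 3,5-dibromo-4-methoxybenzaldehyde | COc1c(Br)cc(C=O)cc1Br | intermediate
9 | prenylboronic acid pinacol ester (4,4,5,5-tetramethyl-2-(3-methylbut-2-enyl)-1,3,2-dioxaborolane) | CC(C)=CCB1OC(C)(C)C(C)(C)O1 | starting material
10 | 4-methoxy-3,5-bis(3-methylbut-2-enyl)benzaldehyde | COc1c(CC=C(C)C)cc(C=O)cc1CC=C(C)C | intermediate
11 | 5-(2,2-dibromoethenyl)-2-methoxy-1,3-bis(3-methylbut-2-enyl)benzene | COc1c(CC=C(C)C)cc(C=C(Br)Br)cc1CC=C(C)C | intermediate
12 | lithium [4-methoxy-3,5-bis(3-methylbut-2-enyl)phenyl]acetylide | [Li+].[C-]#Cc1cc(CC=C(C)C)c(OC)c(CC=C(C)C)c1 | intermediate (not isolated)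
13 | 3-[4-methoxy-3,5-bis(3-methylbut-2-enyl)phenyl]prop-2-ynoic acid | OC(=O)C#Cc1cc(CC=C(C)C)c(OC)c(CC=C(C)C)c1 | intermediate
14 | 3-bromo-5-(methoxymethoxy)benzyne (aryne carbons C1 and C2, bromine on C3) | BrC1=CC(OCOC)=CC#C1 | intermediate (not isolated)
15 | caesium 3-bromo-5-(methoxymethoxy)-2-{3-[4-methoxy-3,5-bis(3-methylbut-2-enyl)phenyl]prop-2-ynoyl}phenoxide | [Cs+].[O-]c1cc(OCOC)cc(Br)c1C(=O)C#Cc1cc(CC=C(C)C)c(OC)c(CC=C(C)C)c1 | intermediate (not isolated)
16 | 5-bromo-7-(methoxymethoxy)-2-[4-methoxy-3,5-bis(3-methylbut-2-enyl)phenyl]chromen-4-one | O=c1cc(-c2cc(CC=C(C)C)c(OC)c(CC=C(C)C)c2)oc2cc(OCOC)cc(Br)c12 | intermediate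
17 | 7-(methoxymethoxy)-2-[4-methoxy-3,5-bis(3-methylbut-2-enyl)phenyl]chromen-4-one | O=c1cc(-c2cc(CC=C(C)C)c(OC)c(CC=C(C)C)c2)oc2cc(OCOC)ccc12 | intermediate
18 | (2S)-4-[diethoxy(methyl)silyloxy]-7-(methoxymethoxy)-2-[4-methoxy-3,5-bis(3-methylbut-2-enyl)phenyl]-2H-chromene | COc1c(CC=C(C)C)cc([C@@H]2C=C(O[Si](C)(OCC)OCC)c3ccc(OCOC)cc3O2)cc1CC=C(C)C | intermediate (not isolated)
19 | (2S)-7-(methoxymethoxy)-2-[4-methoxy-3,5-bis(3-methylbut-2-enyl)phenyl]chroman-4-one | COc1c(CC=C(C)C)cc([C@@H]2CC(=O)c3ccc(OCOC)cc3O2)cc1CC=C(C)C | intermediate
20 | (2S)-7-hydroxy-2-[4-methoxy-3,5-bis(3-methylbut-2-enyl)phenyl]chroman-4-one | COc1c(CC=C(C)C)cc([C@@H]2CC(=O)c3ccc(O)cc3O2)cc1CC=C(C)C | target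

## Step count and least certain steps

Total: 11 steps. Longest linear sequence: 8 steps (7 → 20 through steps 4–11); the ring A branch (1 → 6) adds 3 steps in parallel.

**Step 8 (key step).**
- What may go wrong: protonation of the aryl anion may outrun acyl transfer, so that only O-arylation of the acid occurs. The ortho-bromoaryl anion may expel bromide and form a second aryne. The caesium propiolate may lose CO2 at 125 °C. The OMOM group may erode the orientation of addition.
- Why: the anion beside bromine is stabilised and hindered, so its attack on the ester carbonyl is slower than for an unsubstituted aryne.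
- Fallback: sets out from 11 and rejoins the route at 17, replacing steps 7, 8 and 9. Commercial 2,4-dihydroxybenzaldehyde F1 would be protected selectively at the non-chelated 4-hydroxyl (MOMCl, K2CO3, acetone) to 2-hydroxy-4-(methoxymethoxy)benzaldehyde F2. Acetylide 12, generated from 11 as in step 7, would be added in place of CO2 to the sodium phenoxide of F2 (NaH, THF, −78 → 0 °C) to give racemic 1-[2-hydroxy-4-(methoxymethoxy)phenyl]-3-[4-methoxy-3,5-bis(3-methylbut-2-enyl)phenyl]prop-2-yn-1-ol F3. MnO2 in CH2Cl2 would oxidise the benzylic, propargylic carbinol to the ortho-hydroxyaryl ynone 1-[2-hydroxy-4-(methoxymethoxy)phenyl]-3-[4-methoxy-3,5-bis(3-methylbut-2-enyl)phenyl]prop-2-yn-1-one F4. Et2NH in EtOH would close ring C by the 6-endo path through the enaminone to 17. No aryne and no bromine are involved.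

**Step 10.**
- What may go wrong: slow hydride transfer to a 2-aryl vinylogous ester, and with it low conversion; poor facial selectivity; 1,2-reduction after premature protonation of the enolate.
- Why: flavones are less electrophilic at C2 than simple enones, and the 2-aryl group is twisted and bulky.
- Fallback: sets out from 17 and returns at 19. LiBH(s-Bu)3 in THF at −78 °C should give racemic 7-(methoxymethoxy)-2-[4-methoxy-3,5-bis(3-methylbut-2-enyl)phenyl]chroman-4-one F5 by conjugate reduction. Kinetic resolution by asymmetric transfer hydrogenation (RuCl(p-cymene)[(R,R)-TsDPEN], HCO2H/Et3N, rt, stopped near half conversion) should, by the usual facial rule for aryl ketones, reduce the (2R) ketone to (2R,4R)-7-(methoxymethoxy)-2-[4-methoxy-3,5-bis(3-methylbut-2-enyl)phenyl]chroman-4-ol F6 and leave 19. The two are separable by chromatography, and the prenyl olefins are not touched by this catalyst. The price is a ceiling of half the material.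

**Step 5.**
- What may go wrong: allyl transfer through the γ-carbon (1,1-dimethylallyl isomers); incomplete second coupling at the hindered position; protodeboronation of 9; hydroxide attack on the aldehyde (Cannizzaro disproportionation).
- Why: allylboronates transmetalate with allylic transposition unless the palladium allyl can equilibrate to the less hindered terminus before reductive elimination, and the coupling needs strong aqueous base.
- Fallback: sets out from 8 and returns at 10, with the polarity of the coupling reversed. Miyaura borylation (B2pin2, PdCl2(dppf), KOAc, dioxane, 90 °C) would give 4-methoxy-3,5-bis(4,4,5,5-tetramethyl-1,3,2-dioxaborolan-2-yl)benzaldehyde F7. Coupling with prenyl bromide (Pd(PPh3)4, K2CO3, toluene/H2O, 70 °C) proceeds through a π-prenyl palladium intermediate that delivers the aryl group to the unsubstituted terminus, and uses only carbonate as base.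

**Step 9.**
- What may go wrong: migration of the prenyl double bonds into conjugation with ring B by palladium hydride; partial reduction of the C2=C3 bond.
- Why: a palladium hydride is an intermediate of the cycle, and the ArCH2–CH=C unit can isomerise.
- Fallback: sets out from 16 and returns at 17 with no new compound. Radical chain reduction with (Me3Si)3SiH and AIBN in toluene at 80 °C removes the bromine through an aryl radical, with no metal hydride present.

## Further compounds

F1 | step 8 | 2,4-dihydroxybenzaldehyde | O=Cc1ccc(O)cc1O
F2 | step 8 | 2-hydroxy-4-(methoxymethoxy)benzaldehyde | COCOc1ccc(C=O)c(O)c1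
F3 | step 8 | 1-[2-hydroxy-4-(methoxymethoxy)phenyl]-3-[4-methoxy-3,5-bis(3-methylbut-2-enyl)phenyl]prop-2-yn-1-ol (racemic) | COCOc1ccc(C(O)C#Cc2cc(CC=C(C)C)c(OC)c(CC=C(C)C)c2)c(O)c1
F4 | step 8 | 1-[2-hydroxy-4-(methoxymethoxy)phenyl]-3-[4-methoxy-3,5-bis(3-methylbut-2-enyl)phenyl]prop-2-yn-1-one | COCOc1ccc(C(=O)C#Cc2cc(CC=C(C)C)c(OC)c(CC=C(C)C)c2)c(O)c1
F5 | step 10 | 7-(methoxymethoxy)-2-[4-methoxy-3,5-bis(3-methylbut-2-enyl)phenyl]chroman-4-one (racemic) | COc1c(CC=C(C)C)cc(C2CC(=O)c3ccc(OCOC)cc3O2)cc1CC=C(C)C
F6 | step 10 | (2R,4R)-7-(methoxymethoxy)-2-[4-methoxy-3,5-bis(3-methylbut-2-enyl)phenyl]chroman-4-ol | COc1c(CC=C(C)C)cc([C@H]2C[C@@H](O)c3ccc(OCOC)cc3O2)cc1CC=C(C)C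
F7 | step 5 | 4-methoxy-3,5-bis(4,4,5,5-tetramethyl-1,3,2-dioxaborolan-2-yl)benzaldehyde | COc1c(B2OC(C)(C)C(C)(C)O2)cc(C=O)cc1B1OC(C)(C)C(C)(C)O1
F0 | step 9 | none | none
A1 | alternative 1 | (2S)-4-(tert-butyldimethylsilyloxy)-7-(methoxymethoxy)-2-[4-methoxy-3,5-bis(3-methylbut-2-enyl)phenyl]-2H-chromene | COc1c(CC=C(C)C)cc([C@@H]2C=C(O[Si](C)(C)C(C)(C)C)c3ccc(OCOC)cc3O2)cc1CC=C(C)C
A2 | alternative 1 | tert-butyl{[1-(4-(methoxymethoxy)-2-{[(1S)-1-[4-methoxy-3,5-bis(3-methylbut-2-enyl)phenyl]prop-2-enyl]oxy}phenyl)ethenyl]oxy}dimethylsilane | COc1c(CC=C(C)C)cc([C@H](C=C)Oc2cc(OCOC)ccc2C(=C)O[Si](C)(C)C(C)(C)C)cc1CC=C(C)C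
A3 | alternative 2 | 7-(methoxymethoxy)-2-[4-methoxy-3,5-bis(3-methylbut-2-enyl)phenyl]chromen-4-one (identical with 17) | O=c1cc(-c2cc(CC=C(C)C)c(OC)c(CC=C(C)C)c2)oc2cc(OCOC)ccc12
A4 | alternative 2 | 2-iodo-5-(methoxymethoxy)phenol | COCOc1ccc(I)c(O)c1
A5 | alternative 2 | 5-ethynyl-2-methoxy-1,3-bis(3-methylbut-2-enyl)benzene | C#Cc1cc(CC=C(C)C)c(OC)c(CC=C(C)C)c1
A6 | alternative 3 | (2S,4S)-7-(methoxymethoxy)-2-[4-methoxy-3,5-bis(3-methylbut-2-enyl)phenyl]chroman-4-ol | COc1c(CC=C(C)C)cc([C@@H]2C[C@H](O)c3ccc(OCOC)cc3O2)cc1CC=C(C)C
A7 | alternative 3 | (1S,3S)-1-[2-bromo-4-(methoxymethoxy)phenyl]-3-[4-methoxy-3,5-bis(3-methylbut-2-enyl)phenyl]propane-1,3-diol | COc1c(CC=C(C)C)cc([C@@H](O)C[C@H](O)c2ccc(OCOC)cc2Br)cc1CC=C(C)C
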